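**Retrosynthetic overview**

1. Disconnect C2–C1': ring B comes from 2,3,6-trimethoxyphenol (6); rings A/C come from a 4-ethoxybenzopyrylium ion built in the same flask from acetophenone 2 and triethyl orthoformate, which supplies C2.
2. Enabling feature: C1' of ring B is para to the free 4'-OH and both carbons ortho to that OH (C3', C5') carry OMe, so C1' is the only phenol-activated C–H of 6. C2 of ring C is the O1-bound end of the vinylogous ester O1–C2=C3–C4=O, i.e. the electrophilic α-carbon of a pyrylium ion.
3. Key step: a three-component annulation/arylation/dehydrogenation closes ring C (C3–C2, O1–C2) and forms C2–C1' in one operation.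
4. Ring order: ring A is bought (phloroacetophenone, then benzylated); ring B is made from 1,2,4-trimethoxybenzene; ring C is formed last, in the key step; hydrogenolysis then frees 5-OH and 7-OH.

Key step: step 3

Remark on the chemistry: the target is a planar, achiral flavone with no stereocentre, so no configuration has to be set. The only stereocentre on the route (C2 of intermediate 9) forms as a racemate and is destroyed in the same flask.

**Step 1**
Reactants: 1 2',4',6'-trihydroxyacetophenone
Product: 2 1-[2,4-bis(benzyloxy)-6-hydroxyphenyl]ethan-1-one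
Conditions: BnBr (2.05 equiv), K2CO3 (2.1 equiv), DMF, rt
Reagents that add atoms: benzyl bromide, BrCc1ccccc1
Why: Williamson etherification, in which the 4-OH and one ortho OH are alkylated while the remaining ortho OH, held in a hydrogen bond to the acetyl carbonyl, is the least acidic and least nucleophilic site and should stay free.

**Step 2**
Reactants: 3 1,2,4-trimethoxybenzene
Product: 6 2,3,6-trimethoxyphenol, via aryllithium 4 (not isolated), via lithium aryltrimethoxyborate 5 (not isolated)
Conditions: n-BuLi, THF, 0 °C → rt; B(OMe)3, −78 °C → rt; AcOH, 30% aq H2O2, 0 °C → rt; Na2SO3 quench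
Reagents that add atoms: hydrogen peroxide, OO (the phenolic oxygen of 6); n-butyllithium, [Li]CCCC (Li of 4 only); trimethyl borate, COB(OC)OC (the B(OMe)3 unit of 5 only)
Why: Directed ortho-metalation should occur at C3 of 3, the only C–H flanked by two methoxy groups, and after trapping as the borate the peroxide-induced 1,2-aryl shift from boron to oxygen (boronate oxidation) places the OH exactly at the lithiated carbon.

**Step 3**
Reactants: 2 1-[2,4-bis(benzyloxy)-6-hydroxyphenyl]ethan-1-one; 7 triethyl orthoformate; 6 2,3,6-trimethoxyphenol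
Product: 11 5,7-bis(benzyloxy)-2-(4-hydroxy-2,3,5-trimethoxyphenyl)-4H-chromen-4-one, via benzopyrylium tetrafluoroborate 8 (not isolated), via 2H-chromene adduct 9 (not isolated), via 4-ethoxyflavylium tetrafluoroborate 10 (not isolated)
Conditions: (i) 7 (3 equiv), HBF4·OEt2 (1.1 equiv), CH2Cl2, 0 °C → rt; Et2O, supernatant decanted in the same flask; (ii) 6 (0.95 equiv), 2,6-lutidine (1.05 equiv), MeCN, −20 °C → rt; (iii) DDQ (1.05 equiv), 0 °C; (iv) H2O/THF, 40 °C; aq NaHCO3 work-up
Reagents that add atoms: water, O (the C4 carbonyl oxygen of 11, introduced on hydrolysis of 10); triethyl orthoformate 7, CCOC(OCC)OCC (C2 of ring C and the OEt group of 8–10; already listed as reactant); tetrafluoroboric acid diethyl etherate, [H+].F[B-](F)(F)F (counter-ion of 8 and 10 only)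
Why: Proposed new method: acid converts the orthoformate into the diethoxycarbenium ion, which is attacked by the enol of methyl ketone 2 (C3–C2 bond); the phenolic OH then closes ring C at the same carbon (O1–C2, a geometrically favoured 6-endo-trig oxa-Michael addition to the β-ethoxyenone followed by loss of EtOH), and O-ethylation at C4 gives the 4-ethoxybenzopyrylium ion 8, a second orthoformate scavenging the water formed. The lutidine-buffered phenol 6 then adds through its para carbon to C2 of 8 (Friedel–Crafts-type SEAr, forming C2–C1'), DDQ abstracts the doubly activated C2 hydride of 9 to give flavylium ion 10, and water displaces the 4-OEt group by addition–elimination to leave the flavone carbonyl. The closest known reactions are the separate stages, namely formation of 4-ethoxybenzopyrylium salts from o-hydroxyacetophenones with orthoformate and strong acid, addition of electron-rich arenes to C2 of benzopyrylium salts, quinone dehydrogenation of 2H-flavenes to flavylium salts and hydrolysis of 4-alkoxyflavylium salts to flavones; what is new is merging them in one flask with a free phenol as the arene. The only stereocentre formed (C2 of 9) is racemic and is erased by the hydride abstraction. Site selectivity on 6 is secured because only C4 is para to the free OH, both ortho positions are blocked by OMe and C5 is meta to OH, so phenol(ate)-type C-attack can occur only at the carbon that becomes C1', while O-attack gives a labile aryl acetal that reverts to 8. Site selectivity on 8 is secured because C2 is the unsubstituted α-position of the pyrylium ring, whereas C4 carries OEt and is shielded by the peri 5-OBn group, so addition there is only reversible ketal formation.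

**Step 4**
Reactants: 11 5,7-bis(benzyloxy)-2-(4-hydroxy-2,3,5-trimethoxyphenyl)-4H-chromen-4-one
Product: 12 5,7,4'-trihydroxy-2',3',5'-trimethoxyflavone
Conditions: H2 (1 atm), 10% Pd/C, EtOAc/MeOH, rt
Reagents that add atoms: none
Why: Pd-catalysed hydrogenolysis should cleave only the two benzyl aryl ethers, since methyl ethers are inert and the C2=C3 bond of the cross-conjugated γ-pyrone (a vinylogous ester) is not expected to be reduced at 1 atm and room temperature; no stereocentre is involved.

**Compound list**

1 | 2',4',6'-trihydroxyacetophenone (phloroacetophenone) | CC(=O)c1c(O)cc(O)cc1O | starting material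
2 | 1-[2,4-bis(benzyloxy)-6-hydroxyphenyl]ethan-1-one | CC(=O)c1c(O)cc(OCc2ccccc2)cc1OCc1ccccc1 | intermediate
3 | 1,2,4-trimethoxybenzene | COc1ccc(OC)c(OC)c1 | starting material
4 | (2,3,6-trimethoxyphenyl)lithium | [Li]c1c(OC)ccc(OC)c1OC | intermediate
5 | lithium trimethoxy(2,3,6-trimethoxyphenyl)borate | [Li+].CO[B-](OC)(OC)c1c(OC)ccc(OC)c1OC | intermediate
6 | 2,3,6-trimethoxyphenol | COc1ccc(OC)c(OC)c1O | intermediate
7 | triethyl orthoformate | CCOC(OCC)OCC | starting material
8 | 5,7-bis(benzyloxy)-4-ethoxychromenylium tetrafluoroborate | CCOc1cc[o+]c2cc(OCc3ccccc3)cc(OCc3ccccc3)c12.F[B-](F)(F)F | intermediate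
9 | 4-[5,7-bis(benzyloxy)-4-ethoxy-2H-chromen-2-yl]-2,3,6-trimethoxyphenol (racemic) | CCOC1=CC(c2cc(OC)c(O)c(OC)c2OC)Oc2cc(OCc3ccccc3)cc(OCc3ccccc3)c21 | intermediate
10 | 5,7-bis(benzyloxy)-4-ethoxy-2-(4-hydroxy-2,3,5-trimethoxyphenyl)chromenylium tetrafluoroborate | CCOc1cc(-c2cc(OC)c(O)c(OC)c2OC)[o+]c2cc(OCc3ccccc3)cc(OCc3ccccc3)c12.F[B-](F)(F)F | intermediate
11 | 5,7-bis(benzyloxy)-2-(4-hydroxy-2,3,5-trimethoxyphenyl)-4H-chromen-4-one | COc1cc(-c2cc(=O)c3c(OCc4ccccc4)cc(OCc4ccccc4)cc3o2)c(OC)c(OC)c1O | intermediate
12 | 5,7,4'-trihydroxy-2',3',5'-trimethoxyflavone | COc1cc(-c2cc(=O)c3c(O)cc(O)cc3o2)c(OC)c(OC)c1O | target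

**Totals**

Total step count: 4. Longest linear sequence: 3 steps (1 → 3 → 4, or 2 → 3 → 4).

**Steps most likely to fail**

Step 3 (Proposed new method). Several processes may go wrong:
- the carbenium ion may attack the electron-rich ring A instead of the ketone enol;
- a benzyl group may be transferred from the alkoxy-stabilised cation to the phenol;
- orthoformate carried over may formylate 6;
- hydride abstraction may be incomplete, so that the adduct hydrolyses to the flavanone.

The fallback uses known chemistry, sets out from 2 and 6 and returns to the route at 12. Acetophenone 2 is condensed with DMF dimethyl acetal to (E)-1-[2,4-bis(benzyloxy)-6-hydroxyphenyl]-3-(dimethylamino)prop-2-en-1-one F1, which should cyclise with HCl to 5,7-bis(benzyloxy)-4H-chromen-4-one F2. Phenol 6 is brominated para to the OH with NBS to 4-bromo-2,3,6-trimethoxyphenol F3 and benzylated to 1-(benzyloxy)-4-bromo-2,3,6-trimethoxybenzene F4. Bromine–lithium exchange, B(OiPr)3 and acid hydrolysis then give [4-(benzyloxy)-2,3,5-trimethoxyphenyl]boronic acid F5. A Pd(II)-catalysed oxidative Heck arylation of chromone F2 at C2 with F5 (Pd(TFA)2, oxidant) should give 5,7-bis(benzyloxy)-2-[4-(benzyloxy)-2,3,5-trimethoxyphenyl]-4H-chromen-4-one F6, and hydrogenolysis under the conditions of step 4 gives 12.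

Step 2. The di-ortho-alkoxy arylborate may undergo protodeboronation before the boron-to-oxygen shift, or the very electron-rich phenol may be over-oxidised by peroxide. The fallback sets out from 3 and returns at 6. The same aryllithium is quenched with DMF to 2,3,6-trimethoxybenzaldehyde F8, Baeyer–Villiger oxidation with mCPBA gives 2,3,6-trimethoxyphenyl formate F9, and methanolysis (K2CO3, MeOH) after the oxidant has been destroyed releases 6. The oxygen therefore stays masked as an ester for as long as peroxide is present.

Step 1. Selectivity between the free and the chelated hydroxyls may be lost, giving over-alkylation. The fallback sets out from 1 and returns at 2. Phloroacetophenone is exhaustively benzylated (excess BnBr, K2CO3, DMF, 60 °C) to 1-[2,4,6-tris(benzyloxy)phenyl]ethan-1-one F7, and the one benzyl ether ortho to the carbonyl is then removed by chelation-controlled cleavage (MgBr2·OEt2, toluene/Et2O, reflux) to give 2. Selectivity is then set by deprotection, not by alkylation.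

**Further compounds**

F1 | step 3 | (E)-1-[2,4-bis(benzyloxy)-6-hydroxyphenyl]-3-(dimethylamino)prop-2-en-1-one | CN(C)/C=C/C(=O)c1c(O)cc(OCc2ccccc2)cc1OCc1ccccc1
F2 | step 3 | 5,7-bis(benzyloxy)-4H-chromen-4-one | O=c1ccoc2cc(OCc3ccccc3)cc(OCc3ccccc3)c12
F3 | step 3 | 4-bromo-2,3,6-trimethoxyphenol | Oc1c(OC)cc(Br)c(OC)c1OC
F4 | step 3 | 1-(benzyloxy)-4-bromo-2,3,6-trimethoxybenzene | COc1cc(Br)c(OC)c(OC)c1OCc1ccccc1
F5 | step 3 | [4-(benzyloxy)-2,3,5-trimethoxyphenyl]boronic acid | COc1cc(B(O)O)c(OC)c(OC)c1OCc1ccccc1
F6 | step 3 | 5,7-bis(benzyloxy)-2-[4-(benzyloxy)-2,3,5-trimethoxyphenyl]-4H-chromen-4-one | COc1cc(-c2cc(=O)c3c(OCc4ccccc4)cc(OCc4ccccc4)cc3o2)c(OC)c(OC)c1OCc1ccccc1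
F7 | step 1 | 1-[2,4,6-tris(benzyloxy)phenyl]ethan-1-one | CC(=O)c1c(OCc2ccccc2)cc(OCc2ccccc2)cc1OCc1ccccc1
F8 | step 2 | 2,3,6-trimethoxybenzaldehyde | O=Cc1c(OC)ccc(OC)c1OC
F9 | step 2 | 2,3,6-trimethoxyphenyl formate | O=COc1c(OC)ccc(OC)c1OC
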